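**Plan**
1. Retrosynthetic cuts: C3–OH goes back to C3–OCHO, and this to C3–CHO on a C3=C4 chromene (Baeyer–Villiger retron). Then O1–C2 and C3–C4 of the pyran ring are cut together, and finally the O7–acyl bond.
2. Enabling feature: ring A has a local twofold axis through C4a and C7. O1 and O5 are therefore ortho twins and O7 is the unique para oxygen, so the gallate can be fixed at O7 on a symmetric aldehyde. In the pyran ring, O1 (nucleophile) and C4 (electrophile) on ring A match C2 (electrophile) and C3 (nucleophile) of an enal under iminium/enamine catalysis.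
3. Forward order: rings A, B and D (galloyl) are bought. A and D are joined as the ester, one ortho oxygen is unmasked, and the pyran ring closes last in the annulation that also brings in ring B.
4. Stereochemistry: C2 (R) comes from the (S)-diarylprolinol silyl ether catalyst. C3 (R) comes from syn delivery of H2 to the enol formate on the face anti to the C2 aryl group, which gives 2,3-cis. C2 never sits next to a carbonyl group.
5. Helpers: the C3 formyl group activates the annulation and is then exchanged for oxygen. All benzyl ethers fall in the same hydrogenation.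

Key step: step 5

Remark: 1, 4 and 7 are taken as catalogue compounds. The sense of induction in step 5 is assigned from the usual face-shielding model of (S)-diarylprolinol silyl ethers.

**Step 1**
Reactants: 1 3,5-bis(benzyloxy)phenol
Product: 3 4-hydroxy-2,6-bis(benzyloxy)benzaldehyde, via aryl iminium chloride 2 (not isolated)
Conditions: POCl3, DMF, 0 °C to rt; then ice-water
Reagents that add atoms: N,N-dimethylformamide, CN(C)C=O; water, O; phosphoryl chloride, O=P(Cl)(Cl)Cl (chloride of 2 only)
Why: Vilsmeier–Haack formylation, in which the free OH is the strongest para director and the site between the two benzyloxy groups is activated by all three oxygens, as in the known para-formylation of 3,5-dimethoxyphenol; the chelated, less polar ortho isomer is removed by chromatography.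

**Step 2**
Reactants: 3 4-hydroxy-2,6-bis(benzyloxy)benzaldehyde; 4 3,4,5-tris(benzyloxy)benzoic acid
Product: 5 3,5-bis(benzyloxy)-4-formylphenyl 3,4,5-tris(benzyloxy)benzoate
Conditions: DCC, DMAP (cat.), CH2Cl2, 0 °C to rt
Reagents that add atoms: none
Why: Steglich esterification of the only free hydroxyl group places the gallate on the oxygen para to the formyl group (future O7) with no regiochemical choice.

**Step 3**
Reactants: 5 3,5-bis(benzyloxy)-4-formylphenyl 3,4,5-tris(benzyloxy)benzoate
Product: 6 3-(benzyloxy)-4-formyl-5-hydroxyphenyl 3,4,5-tris(benzyloxy)benzoate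
Conditions: MgBr2·OEt2 (1.2 equiv), toluene–Et2O, reflux; 1 M HCl work-up
Reagents that add atoms: none
Why: Chelation-controlled debenzylation, in which Mg(II) bridges the formyl oxygen and one of the two equivalent ortho benzyloxy oxygens and bromide removes that benzyl group only; the magnesium phenolate chelate then slows a second cleavage, and the gallate benzyl ethers, which are not ortho to a carbonyl group, stay.

**Step 4**
Reactants: 7 3,4,5-tris(benzyloxy)benzaldehyde
Product: 8 (E)-3-[3,4,5-tris(benzyloxy)phenyl]prop-2-enal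
Conditions: Ph3P=CHCHO, toluene, 80 °C
Reagents that add atoms: (triphenylphosphoranylidene)acetaldehyde, O=CC=P(c1ccccc1)(c1ccccc1)c1ccccc1
Why: Wittig olefination with a stabilised ylide should give the E-enal by two-carbon homologation in one operation.

**Step 5**
Reactants: 6 3-(benzyloxy)-4-formyl-5-hydroxyphenyl 3,4,5-tris(benzyloxy)benzoate; 8 (E)-3-[3,4,5-tris(benzyloxy)phenyl]prop-2-enal
Product: 9 (2R)-5-(benzyloxy)-3-formyl-2-[3,4,5-tris(benzyloxy)phenyl]-2H-chromen-7-yl 3,4,5-tris(benzyloxy)benzoate
Conditions: (S)-2-[diphenyl(trimethylsilyloxy)methyl]pyrrolidine (20 mol %), 2-nitrobenzoic acid (20 mol %), 4 Å MS, toluene, rt, dark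
Reagents that add atoms: none
Why: The amine condenses with 8 to an E-configured s-trans iminium ion, the single free phenol oxygen of 6 adds to its β-carbon (O1–C2), the enamine so formed attacks the neighbouring formyl carbon through C3 (C3–C4), and loss of water followed by hydrolysis releases 9 and the catalyst. The closest known reaction type is the organocatalytic domino oxa-Michael/aldol condensation of salicylaldehydes with cinnamaldehydes to 2-aryl-2H-chromene-3-carbaldehydes. The pyran ring closes in the aldol event as a 6-(enolexo)-exo-trig closure that follows the intermolecular conjugate addition. C2 is the only stereocentre that remains and is controlled by the catalyst: the CPh2(OSiMe3) group shields one face of the iminium ion, so that oxygen should enter from the open face to give 2R, while the transient centres at C3 and C4 are erased by dehydration. The step needs 1,4- rather than 1,2-addition, one defined phenol oxygen and an irreversible exit from the reversible oxa-Michael equilibrium: the iminium LUMO directs the phenol to the β-carbon, 6 has only one free OH with the gallate fixed para to the formyl group (future O7) and benzyl on the twin oxygen (future O5), and conjugation of the new C3=C4 bond with ring A drives the dehydration. The hindered amine should not be acylated by the electron-rich benzoate, and light is excluded because 2H-chromenes can ring-open photochemically, which would racemise C2.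

**Step 6**
Reactants: 9 (2R)-5-(benzyloxy)-3-formyl-2-[3,4,5-tris(benzyloxy)phenyl]-2H-chromen-7-yl 3,4,5-tris(benzyloxy)benzoate
Product: 10 (2R)-5-(benzyloxy)-3-(formyloxy)-2-[3,4,5-tris(benzyloxy)phenyl]-2H-chromen-7-yl 3,4,5-tris(benzyloxy)benzoate
Conditions: mCPBA (1.05 equiv), CH2Cl2, 0 °C
Reagents that add atoms: 3-chloroperoxybenzoic acid, O=C(OO)c1cccc(Cl)c1
Why: Baeyer–Villiger oxidation of an α-substituted cinnamaldehyde-type enal, in which the peracid adds to the formyl group and the electron-rich alkenyl carbon C3 migrates in preference to hydrogen to give the enol formate; the acceptor-substituted C3=C4 bond of 9 resists epoxidation and C2 is not touched.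

**Step 7**
Reactants: 10 (2R)-5-(benzyloxy)-3-(formyloxy)-2-[3,4,5-tris(benzyloxy)phenyl]-2H-chromen-7-yl 3,4,5-tris(benzyloxy)benzoate
Product: 11 (2R,3R)-3-(formyloxy)-5-hydroxy-2-(3,4,5-trihydroxyphenyl)chroman-7-yl 3,4,5-trihydroxybenzoate
Conditions: H2 (1 atm), Pd(OH)2/C, THF–EtOAc, rt
Reagents that add atoms: none
Why: Heterogeneous syn hydrogenation of C3=C4 should occur on the face opposite the C2 aryl group, which allylic strain against the C3 formyloxy group holds pseudoaxial, so that H3 ends trans and the oxygen cis to the aryl group (3R), as in the classical hydrogenation of 3-oxygenated flavenes to 2,3-cis-flavan-3-ols; the seven benzyl ethers are hydrogenolysed while both esters persist in the alcohol-free solvent.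

**Step 8**
Reactants: 11 (2R,3R)-3-(formyloxy)-5-hydroxy-2-(3,4,5-trihydroxyphenyl)chroman-7-yl 3,4,5-trihydroxybenzoate
Product: 12 epigallocatechin 7-O-gallate, (2R,3R)-3,5-dihydroxy-2-(3,4,5-trihydroxyphenyl)chroman-7-yl 3,4,5-trihydroxybenzoate
Conditions: HCl (0.05 M) in MeOH, 0 °C to rt, Ar
Reagents that add atoms: none
Why: Acid-catalysed transesterification removes the alkyl formate far faster than it attacks the aryl benzoate, whose carbonyl group is deactivated by the para hydroxyl group, and cold dilute acid under argon avoids both C2 epimerisation and autoxidation of the pyrogallol rings.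

**Compound list**
1 | 3,5-bis(benzyloxy)phenol | Oc1cc(OCc2ccccc2)cc(OCc2ccccc2)c1 | starting material
2 | [2,6-bis(benzyloxy)-4-hydroxyphenyl]methylidene-dimethyliminium chloride | C[N+](C)=Cc1c(OCc2ccccc2)cc(O)cc1OCc1ccccc1.[Cl-] | intermediate
3 | 4-hydroxy-2,6-bis(benzyloxy)benzaldehyde | O=Cc1c(OCc2ccccc2)cc(O)cc1OCc1ccccc1 | intermediate
4 | 3,4,5-tris(benzyloxy)benzoic acid | OC(=O)c1cc(OCc2ccccc2)c(OCc2ccccc2)c(OCc2ccccc2)c1 | starting material
5 | 3,5-bis(benzyloxy)-4-formylphenyl 3,4,5-tris(benzyloxy)benzoate | O=Cc1c(OCc2ccccc2)cc(OC(=O)c2cc(OCc3ccccc3)c(OCc3ccccc3)c(OCc3ccccc3)c2)cc1OCc1ccccc1 | intermediate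
6 | 3-(benzyloxy)-4-formyl-5-hydroxyphenyl 3,4,5-tris(benzyloxy)benzoate | O=Cc1c(O)cc(OC(=O)c2cc(OCc3ccccc3)c(OCc3ccccc3)c(OCc3ccccc3)c2)cc1OCc1ccccc1 | intermediate
7 | 3,4,5-tris(benzyloxy)benzaldehyde | O=Cc1cc(OCc2ccccc2)c(OCc2ccccc2)c(OCc2ccccc2)c1 | starting material
8 | (E)-3-[3,4,5-tris(benzyloxy)phenyl]prop-2-enal | O=C/C=C/c1cc(OCc2ccccc2)c(OCc2ccccc2)c(OCc2ccccc2)c1 | intermediate
9 | (2R)-5-(benzyloxy)-3-formyl-2-[3,4,5-tris(benzyloxy)phenyl]-2H-chromen-7-yl 3,4,5-tris(benzyloxy)benzoate | O=C(Oc1cc(OCc2ccccc2)c2c(c1)O[C@H](c1cc(OCc3ccccc3)c(OCc3ccccc3)c(OCc3ccccc3)c1)C(C=O)=C2)c1cc(OCc2ccccc2)c(OCc2ccccc2)c(OCc2ccccc2)c1 | intermediate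
10 | (2R)-5-(benzyloxy)-3-(formyloxy)-2-[3,4,5-tris(benzyloxy)phenyl]-2H-chromen-7-yl 3,4,5-tris(benzyloxy)benzoate | O=C(Oc1cc(OCc2ccccc2)c2c(c1)O[C@H](c1cc(OCc3ccccc3)c(OCc3ccccc3)c(OCc3ccccc3)c1)C(OC=O)=C2)c1cc(OCc2ccccc2)c(OCc2ccccc2)c(OCc2ccccc2)c1 | intermediate
11 | (2R,3R)-3-(formyloxy)-5-hydroxy-2-(3,4,5-trihydroxyphenyl)chroman-7-yl 3,4,5-trihydroxybenzoate | O=C(Oc1cc(O)c2c(c1)O[C@H](c1cc(O)c(O)c(O)c1)[C@H](OC=O)C2)c1cc(O)c(O)c(O)c1 | intermediate
12 | epigallocatechin 7-O-gallate | O=C(Oc1cc(O)c2c(c1)O[C@H](c1cc(O)c(O)c(O)c1)[C@H](O)C2)c1cc(O)c(O)c(O)c1 | target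

Total steps: 8. Longest linear sequence: 7 (steps 1, 2, 3, 5, 6, 7, 8).

**Steps most likely to fail**

Step 6. The enol formate is a more electron-rich alkene than the enal and may be epoxidised by the peracid as it forms. Hydrogen migration to the carboxylic acid may also compete with alkenyl migration.
- The fallback replaces the carbon-to-oxygen shift by a carbon-to-nitrogen shift and sets out from 9.
- Pinnick oxidation (NaClO2, NaH2PO4, 2-methyl-2-butene, t-BuOH–THF–H2O) should give the chromene-3-carboxylic acid F1.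
- DPPA and Et3N in toluene convert it to the acyl azide F2, which on warming to 80 °C undergoes Curtius rearrangement to the alkenyl isocyanate F3.
- Brief treatment with dilute aqueous HCl in THF hydrolyses this to the (2R)-flavan-3-one F4.
- L-Selectride in THF at −78 °C delivers hydride anti to the C2 aryl group, faster than it attacks the aryl benzoate, to give the benzylated 2,3-cis alcohol F5.
- Hydrogenolysis (H2, Pd(OH)2/C, THF–MeOH) comes back to the route at 12.

Step 5. Acyl transfer from the activated 4-formylphenyl ester to the secondary amine would strip the gallate and consume the catalyst. Slow aldol closure onto the doubly ortho-substituted, hydrogen-bonded formyl group would give the reversible oxa-Michael step time to erode the enantioselectivity.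
- The fallback takes the ester out of the annulation and attaches it after ring closure, setting out from 3.
- TIPSCl and imidazole in DMF give the silyl ether F6.
- MgBr2·OEt2 removes one ortho benzyl group to give the salicylaldehyde F7.
- With no acyl donor present, the annulation with 8 can be run at higher catalyst and acid loading to give the 7-silyloxy chromene carbaldehyde F8.
- TBAF buffered with AcOH frees the 7-hydroxy chromene carbaldehyde F9.
- DCC/DMAP coupling with 4 comes back to the route at 9.

Step 7. Hydrogenolytic opening of the allylic and benzylic C2–O1 bond may occur before the alkene is saturated. Facial selectivity on the metal surface may also be poor once debenzylation changes the shape of the substrate.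
- The fallback separates alkene reduction from debenzylation and moves the stereocontrol from the substrate to a catalyst, setting out from 10.
- Homogeneous hydrogenation of the cyclic enol ester uses a cationic Rh(I) Me-DuPhos complex, with the ligand enantiomer matched to the C2 bias (H2, CH2Cl2).
- This catalyst does not cleave C–O bonds and should give the fully benzylated 2,3-cis formate F10.
- Hydrogenolysis of the saturated chroman (H2, Pd(OH)2/C, THF–EtOAc) then comes back to the route at 11.

**Further compounds**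
F1 | step 6 | (2R)-5-(benzyloxy)-7-{[3,4,5-tris(benzyloxy)benzoyl]oxy}-2-[3,4,5-tris(benzyloxy)phenyl]-2H-chromene-3-carboxylic acid | O=C(Oc1cc(OCc2ccccc2)c2c(c1)O[C@H](c1cc(OCc3ccccc3)c(OCc3ccccc3)c(OCc3ccccc3)c1)C(C(=O)O)=C2)c1cc(OCc2ccccc2)c(OCc2ccccc2)c(OCc2ccccc2)c1
F2 | step 6 | acyl azide of F1 | O=C(Oc1cc(OCc2ccccc2)c2c(c1)O[C@H](c1cc(OCc3ccccc3)c(OCc3ccccc3)c(OCc3ccccc3)c1)C(C(=O)N=[N+]=[N-])=C2)c1cc(OCc2ccccc2)c(OCc2ccccc2)c(OCc2ccccc2)c1
F3 | step 6 | (2R)-5-(benzyloxy)-3-isocyanato-2-[3,4,5-tris(benzyloxy)phenyl]-2H-chromen-7-yl 3,4,5-tris(benzyloxy)benzoate | O=C(Oc1cc(OCc2ccccc2)c2c(c1)O[C@H](c1cc(OCc3ccccc3)c(OCc3ccccc3)c(OCc3ccccc3)c1)C(N=C=O)=C2)c1cc(OCc2ccccc2)c(OCc2ccccc2)c(OCc2ccccc2)c1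
F4 | step 6 | (2R)-5-(benzyloxy)-3-oxo-2-[3,4,5-tris(benzyloxy)phenyl]chroman-7-yl 3,4,5-tris(benzyloxy)benzoate | O=C(Oc1cc(OCc2ccccc2)c2c(c1)O[C@H](c1cc(OCc3ccccc3)c(OCc3ccccc3)c(OCc3ccccc3)c1)C(=O)C2)c1cc(OCc2ccccc2)c(OCc2ccccc2)c(OCc2ccccc2)c1
F5 | step 6 | (2R,3R)-5-(benzyloxy)-3-hydroxy-2-[3,4,5-tris(benzyloxy)phenyl]chroman-7-yl 3,4,5-tris(benzyloxy)benzoate | O=C(Oc1cc(OCc2ccccc2)c2c(c1)O[C@H](c1cc(OCc3ccccc3)c(OCc3ccccc3)c(OCc3ccccc3)c1)[C@H](O)C2)c1cc(OCc2ccccc2)c(OCc2ccccc2)c(OCc2ccccc2)c1
F6 | step 5 | 2,6-bis(benzyloxy)-4-[(triisopropylsilyl)oxy]benzaldehyde | O=Cc1c(OCc2ccccc2)cc(O[Si](C(C)C)(C(C)C)C(C)C)cc1OCc1ccccc1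
F7 | step 5 | 2-(benzyloxy)-6-hydroxy-4-[(triisopropylsilyl)oxy]benzaldehyde | O=Cc1c(O)cc(O[Si](C(C)C)(C(C)C)C(C)C)cc1OCc1ccccc1
F8 | step 5 | (2R)-5-(benzyloxy)-2-[3,4,5-tris(benzyloxy)phenyl]-7-[(triisopropylsilyl)oxy]-2H-chromene-3-carbaldehyde | CC(C)[Si](Oc1cc(OCc2ccccc2)c2c(c1)O[C@H](c1cc(OCc3ccccc3)c(OCc3ccccc3)c(OCc3ccccc3)c1)C(C=O)=C2)(C(C)C)C(C)C
F9 | step 5 | (2R)-5-(benzyloxy)-7-hydroxy-2-[3,4,5-tris(benzyloxy)phenyl]-2H-chromene-3-carbaldehyde | Oc1cc(OCc2ccccc2)c2c(c1)O[C@H](c1cc(OCc3ccccc3)c(OCc3ccccc3)c(OCc3ccccc3)c1)C(C=O)=C2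
F10 | step 7 | (2R,3R)-5-(benzyloxy)-3-(formyloxy)-2-[3,4,5-tris(benzyloxy)phenyl]chroman-7-yl 3,4,5-tris(benzyloxy)benzoate | O=C(Oc1cc(OCc2ccccc2)c2c(c1)O[C@H](c1cc(OCc3ccccc3)c(OCc3ccccc3)c(OCc3ccccc3)c1)[C@H](OC=O)C2)c1cc(OCc2ccccc2)c(OCc2ccccc2)c(OCc2ccccc2)c1
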